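**Retrosynthetic overview**

1. The O‑5 ester is made last by opening 3‑methylglutaconic anhydride with the C5–OH (the ring fixes the Z alkene; attack at the non‑conjugated carbonyl leaves the conjugated acid free). The 3‑hydroxypropanoyl group on C1 is carried as a 2‑isoxazoline grown from a C1 aldehyde (nitrile oxide + ethylene).
2. Ring A (C1–C2–C3=C4–C4a–C8a) is cut at C1–C8a and C2–C3 by a Diels–Alder reaction after moving the unsaturation to C4=C4a as a silyl enol ether: 2‑silyloxy diene C3=C4(OSi)–C4a=C8a on ring B plus a (Z)‑enal C1=C2 (sec‑butyl on C2, CH3 and CHO on C1).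
3. Enabling feature: ring A is a cyclohexene whose C1 carries a carbonyl carbon and whose C4 is 1,4 to C1. A C4 oxygen therefore makes ring A a "para" Diels–Alder retron; the resulting C4 ketone later returns the C3=C4 alkene (kinetic enol triflate, reduction) and lets the trans C4a–H be set by equilibration.
4. Ring B is bought as (R)‑5‑methylcyclohex‑2‑enone (C8 stereocentre). Luche reduction, hydroxyl‑directed anti dihydroxylation (C5, C6), acetonide, oxidation, enol triflate and Stille coupling give the diene; the dienophile comes from (R)‑2‑methylbutan‑1‑ol by Z‑selective olefination.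
5. Order of ring formation: ring B (present from the start), then ring A (Diels–Alder). Temporary rings: acetonide (O‑5/O‑6) and isoxazoline (side chain).

Key step: step 11

Assumption: (R)‑5‑methylcyclohex‑2‑en‑1‑one (otherwise three known steps from (R)‑pulegone) and (R)‑2‑methylbutan‑1‑ol are taken as purchasable single enantiomers.

Numbering used for the decalins: C1 (quaternary; CH3 and acyl), C2 (sec‑butyl), C3=C4, C4a, C5 (acyloxy), C6 (OH), C7, C8 (CH3), C8a. The β face carries H‑4a, the C1 methyl, O‑5 and O‑6; the α face carries H‑8a, the C2 sec‑butyl, the C1 acyl carbon and the C8 methyl.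

**Route**

Step 1
Reactants: 1 (R)‑5‑methylcyclohex‑2‑en‑1‑one
Product: 2 (1R,5R)‑5‑methylcyclohex‑2‑en‑1‑ol (OH cis to CH3)
Conditions: NaBH4, CeCl3·7H2O, MeOH, −78 → 0 °C
Reagents that add atoms: none
Why: Luche reduction gives clean 1,2‑reduction; hydride should add along the axial trajectory of the half‑chair with equatorial methyl, so the carbinol OH ends cis to CH3 (as in carvone to cis‑carveol).

Step 2
Reactants: 2 (1R,5R)‑5‑methylcyclohex‑2‑en‑1‑ol
Product: 3 (1α,2β,3β,5α)‑5‑methylcyclohexane‑1,2,3‑triol (2‑OH and 3‑OH cis to each other, trans to 1‑OH and to CH3)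
Conditions: OsO4 (2 mol %), N‑methylmorpholine N‑oxide, acetone/H2O, rt
Reagents that add atoms: N‑methylmorpholine N‑oxide, C[N+]1([O-])CCOCC1; water, O
Why: Upjohn dihydroxylation is suprafacial and should occur anti to the allylic hydroxyl (empirical anti rule for osmylation of allylic alcohols), a face that is also anti to the methyl group; this sets the future C5 and C6 oxygens on the β face.

Step 3
Reactants: 3 (1α,2β,3β,5α)‑5‑methylcyclohexane‑1,2,3‑triol
Product: 4 (1α,2β,3β,5α)‑2,3‑(isopropylidenedioxy)‑5‑methylcyclohexan‑1‑ol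
Conditions: 2,2‑dimethoxypropane, PPTS (cat.), acetone, rt
Reagents that add atoms: 2,2‑dimethoxypropane, COC(C)(C)OC
Why: Acid‑catalysed acetonide formation under thermodynamic control; only the cis‑2,3‑diol can close a cis‑fused dioxolane, so the trans‑disposed 1‑OH stays free.

Step 4
Reactants: 4 (1α,2β,3β,5α)‑2,3‑(isopropylidenedioxy)‑5‑methylcyclohexan‑1‑ol
Product: 5 (2R,3R,5R)‑2,3‑(isopropylidenedioxy)‑5‑methylcyclohexan‑1‑one
Conditions: Dess–Martin periodinane, pyridine, CH2Cl2, 0 °C → rt
Reagents that add atoms: none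
Why: Dess–Martin oxidation of the secondary alcohol is non‑basic, so the α‑alkoxy stereocentre should not epimerize.

Step 5
Reactants: 5 (2R,3R,5R)‑2,3‑(isopropylidenedioxy)‑5‑methylcyclohexan‑1‑one
Product: 6 (3R,5R,6R)‑5,6‑(isopropylidenedioxy)‑3‑methylcyclohex‑1‑en‑1‑yl trifluoromethanesulfonate
Conditions: KN(SiMe3)2, THF, −78 °C; then PhNTf2, −78 → 0 °C
Reagents that add atoms: N‑phenylbis(trifluoromethanesulfonimide), O=S(=O)(N(c1ccccc1)S(=O)(=O)C(F)(F)F)C(F)(F)F
Why: Kinetic enolization with a hindered amide base should remove a proton from the CH2 rather than from the hindered, oxygenated methine, and O‑sulfonylation gives the enol triflate.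

Step 6
Reactants: 6 (3R,5R,6R)‑5,6‑(isopropylidenedioxy)‑3‑methylcyclohex‑1‑en‑1‑yl trifluoromethanesulfonate
Product: 8 1‑[(3R,5R,6S)‑5,6‑(isopropylidenedioxy)‑3‑methylcyclohex‑1‑en‑1‑yl]ethan‑1‑one, via ethoxydiene 7 (not isolated)
Conditions: tributyl(1‑ethoxyvinyl)stannane, Pd(PPh3)4 (5 mol %), LiCl, THF, 65 °C; then 1 M HCl, THF, 0 °C, 15 min
Reagents that add atoms: tributyl(1‑ethoxyvinyl)stannane, CCCC[Sn](CCCC)(CCCC)C(=C)OCC; water, O
Why: Stille coupling of an enol triflate (LiCl) with the 1‑ethoxyvinyl stannane as acetyl anion equivalent; brief cold acid should hydrolyse the enol ether much faster than the acetonide.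

Step 7
Reactants: 8 1‑[(3R,5R,6S)‑5,6‑(isopropylidenedioxy)‑3‑methylcyclohex‑1‑en‑1‑yl]ethan‑1‑one
Product: 9 tert‑butyl({1‑[(3R,5R,6S)‑5,6‑(isopropylidenedioxy)‑3‑methylcyclohex‑1‑en‑1‑yl]ethenyl}oxy)dimethylsilane (2‑silyloxy diene)
Conditions: TBSOTf, Et3N, CH2Cl2, 0 °C
Reagents that add atoms: tert‑butyldimethylsilyl trifluoromethanesulfonate, CC(C)(C)[Si](C)(C)OS(=O)(=O)C(F)(F)F
Why: Soft enolization of a methyl enone deprotonates the methyl group kinetically and should give the cross‑conjugated 2‑silyloxy‑1,3‑diene.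

Step 8
Reactants: 10 (R)‑2‑methylbutan‑1‑ol; 11 ethyl 2‑[bis(2,2,2‑trifluoroethoxy)phosphoryl]propanoate
Product: 13 ethyl (2Z,4R)‑2,4‑dimethylhex‑2‑enoate, via (R)‑2‑methylbutanal 12 (not isolated)
Conditions: TEMPO (10 mol %), PhI(OAc)2, CH2Cl2, rt, aq. NaHCO3 wash; solution added to 11, KN(SiMe3)2, 18‑crown‑6, THF, −78 °C
Reagents that add atoms: none
Why: Oxoammonium oxidation gives the α‑branched aldehyde without epimerization, and Still–Gennari olefination with the trifluoroethyl phosphonate should give the Z trisubstituted enoate (sec‑butyl cis to the ester).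

Step 9
Reactants: 13 ethyl (2Z,4R)‑2,4‑dimethylhex‑2‑enoate
Product: 14 (2Z,4R)‑2,4‑dimethylhex‑2‑en‑1‑ol
Conditions: i‑Bu2AlH (2.2 equiv), CH2Cl2, −78 °C
Reagents that add atoms: none
Why: 1,2‑Reduction of the enoate by the aluminium hydride should leave the alkene geometry untouched.

Step 10
Reactants: 14 (2Z,4R)‑2,4‑dimethylhex‑2‑en‑1‑ol
Product: 15 (2Z,4R)‑2,4‑dimethylhex‑2‑enal
Conditions: Dess–Martin periodinane, pyridine, CH2Cl2, 0 °C; used at once
Reagents that add atoms: none
Why: Buffered Dess–Martin oxidation of the allylic alcohol avoids the acid that would isomerize the Z enal.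

Step 11
Reactants: 9 2‑silyloxy diene; 15 (2Z,4R)‑2,4‑dimethylhex‑2‑enal
Product: 16 Diels–Alder adduct: 4‑(tert‑butyldimethylsilyloxy)‑Δ4(4a)‑octalin‑1α‑carbaldehyde with 1β‑CH3, 2α‑[(R)‑butan‑2‑yl], 5β,6β‑isopropylidenedioxy, 8α‑CH3 and 8aα‑H
Conditions: Al(OC6H3‑2,6‑Ph2)3 (aluminium tris(2,6‑diphenylphenoxide), 1.1 equiv), toluene, −78 → −40 °C
Reagents that add atoms: none
Why: Lewis‑acid‑promoted normal‑demand [4+2] cycloaddition (Diels–Alder) of a 2‑silyloxy diene with an α‑substituted enal, a well‑precedented pairing; it is concerted but asynchronous, the nucleophilic CH2 terminus (C3, activated by the C4 silyloxy group) bonding first to the enal β‑carbon (C2) and the hindered C8a–C1 bond then closing ring A, which fixes the regiochemistry. Ring A is closed in the intermolecular cycloaddition mode as a six‑membered ring, the C4=C4a silyl enol ether remaining as a latent C4 ketone. C1 and C2: suprafacial addition transfers the Z geometry of the enal, so CHO and sec‑butyl end cis (both α) and the C1 methyl β. C8a relative to C1: the exo transition state (aluminium‑bound formyl and sec‑butyl pointing away from the diene, only CH3 and H above it) should be enforced by the bulky aluminium aryloxide, which is known to favour exo adducts, and by the OTBS and C5–O groups that crowd the endo region. C8a relative to ring B: the dienophile should add to the diene face anti to the C8 methyl, which sits pseudoaxial next to the bond‑forming terminus C8a because allylic 1,2‑strain with the silyloxyvinyl group forces the trans‑related C5–O (and hence the C8 methyl) pseudoaxial. The step therefore needs regio‑, exo‑ and π‑facial control and retention of the Z geometry, secured respectively by the C4 oxygen, the bulk of the Lewis acid, the C8 stereocentre and the low temperature in a non‑polar solvent.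

Step 12
Reactants: 16 Diels–Alder adduct (aldehyde)
Product: 17 (E)‑aldoxime of 16 (silyl enol ether intact)
Conditions: NH2OH·HCl, pyridine, EtOH, rt
Reagents that add atoms: hydroxylamine hydrochloride, Cl.NO
Why: Oxime condensation is done while the C4 ketone is still masked as the silyl enol ether, so only the aldehyde reacts.

Step 13
Reactants: 17 (E)‑aldoxime silyl enol ether
Product: 19 trans‑fused (4aβ‑H, 8aα‑H) C4 ketone aldoxime, via cis‑fused ketone 18 (not isolated)
Conditions: Bu4NF, AcOH, THF, 0 °C; then DBU, rt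
Reagents that add atoms: none
Why: Fluoride cleavage of the silyl enol ether followed by base equilibration of the α‑centre C4a; the trans‑fused ketone should be favoured because the cis isomer places C4 axial on ring B, syn to the axial C6 oxygen. The oxime is inert, and a C1 carbanion is too poor a leaving group for retro‑Michael opening.

Step 14
Reactants: 19 trans‑fused C4 ketone aldoxime
Product: 22 trans‑fused C4 ketone carrying a 4,5‑dihydroisoxazol‑3‑yl group at C1α, via hydroximoyl chloride 20 (not isolated), via nitrile oxide 21 (not isolated)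
Conditions: NCS, DMF, rt; then ethylene (balloon), Et3N (slow addition), CH2Cl2, 0 °C → rt
Reagents that add atoms: ethylene, C=C
Why: Chlorination and dehydrochlorination of the aldoxime give a hindered, long‑lived nitrile oxide that undergoes Huisgen 1,3‑dipolar cycloaddition with ethylene; the isoxazoline is a masked β‑hydroxy ketone and no stereocentre is created.

Step 15
Reactants: 22 isoxazoline ketone
Product: 23 C3=C4 enol triflate (4‑trifluoromethanesulfonyloxy‑Δ3‑octalin)
Conditions: KN(SiMe3)2 (1.05 equiv), THF, −78 °C; then PhNTf2, −78 → −20 °C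
Reagents that add atoms: N‑phenylbis(trifluoromethanesulfonimide), O=S(=O)(N(c1ccccc1)S(=O)(=O)C(F)(F)F)C(F)(F)F
Why: Kinetic enolization should occur at the C3 methylene, not at the ring‑fusion methine C4a (which keeps its configuration) nor at the less acidic isoxazoline CH2; O‑triflation then fixes the C3=C4 position.

Step 16
Reactants: 23 C3=C4 enol triflate
Product: 24 Δ3‑octalin with the C3=C4 alkene, C1α isoxazoline and 5β,6β‑acetonide
Conditions: Pd(OAc)2 (5 mol %), PPh3, Bu3N, HCO2H, DMF, 60 °C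
Reagents that add atoms: none
Why: Palladium‑catalysed formate reduction of an enol triflate replaces OTf by H without moving the double bond or touching a stereocentre.

Step 17
Reactants: 24 Δ3‑octalin acetonide
Product: 25 5β,6β‑diol (isoxazoline intact)
Conditions: AcOH/H2O (4:1), 50 °C
Reagents that add atoms: none
Why: Aqueous acid hydrolysis of the acetonide; the isoxazoline and the alkene are stable to these conditions.

Step 18
Reactants: 25 5β,6β‑diol isoxazoline
Product: 27 triol: 5β,6β‑dihydroxy‑Δ3‑octalin with the 3‑hydroxypropanoyl group at C1α, via hydroxy imine 26 (not isolated)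
Conditions: Mo(CO)6 (0.6 equiv), MeCN/H2O (15:1), 80 °C
Reagents that add atoms: water, O
Why: Mo(CO)6‑mediated reductive N–O cleavage of a 2‑isoxazoline and hydrolysis of the β‑hydroxy imine unveil the β‑hydroxy ketone; the reagent does not reduce alkenes.

Step 19
Reactants: 28 3‑methylglutaconic acid (commercial; E isomer drawn, E/Z mixtures behave the same)
Product: 29 3‑methylglutaconic anhydride (4‑methyl‑2H‑pyran‑2,6(3H)‑dione)
Conditions: Ac2O, 60 °C; volatiles removed in vacuo
Reagents that add atoms: none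
Why: Cyclodehydration via the mixed anhydride; the enolizable system lets the E acid isomerize, and only the Z geometry can close the six‑membered anhydride, which locks the alkene as Z.

Step 20
Reactants: 27 triol; 29 3‑methylglutaconic anhydride
Product: 31 tandyukisin C, via stannylene acetal 30 (not isolated)
Conditions: Bu2SnO (1.05 equiv), MeOH, reflux, then evaporation; 29 (1.2 equiv), 1,4‑dioxane, rt; aq. KHSO4 work‑up
Reagents that add atoms: none
Why: Stannylene‑acetal‑mediated regioselective acylation: the dibutylstannylene forms only on the cis‑5,6‑diol and activates its equatorial oxygen (O‑5) over the axial O‑6 and the free primary alcohol. Alcoholysis of the unsymmetrical anhydride at its non‑conjugated, more electrophilic carbonyl should give the CH2‑side ester with the free conjugated acid and the Z alkene retained.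

**Compound list**

1 | (R)‑5‑methylcyclohex‑2‑en‑1‑one | O=C1C=CC[C@@H](C)C1 | starting material
2 | (1R,5R)‑5‑methylcyclohex‑2‑en‑1‑ol | O[C@H]1C=CC[C@@H](C)C1 | intermediate
3 | (1α,2β,3β,5α)‑5‑methylcyclohexane‑1,2,3‑triol | O[C@H]1[C@H](O)[C@H](O)C[C@@H](C)C1 | intermediate
4 | (1α,2β,3β,5α)‑2,3‑(isopropylidenedioxy)‑5‑methylcyclohexan‑1‑ol | O[C@H]1[C@H](O2)[C@H](OC2(C)C)C[C@@H](C)C1 | intermediate
5 | (2R,3R,5R)‑2,3‑(isopropylidenedioxy)‑5‑methylcyclohexan‑1‑one | O=C1[C@H](O2)[C@H](OC2(C)C)C[C@@H](C)C1 | intermediate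
6 | (3R,5R,6R)‑5,6‑(isopropylidenedioxy)‑3‑methylcyclohex‑1‑en‑1‑yl trifluoromethanesulfonate | O=S(=O)(OC=1[C@H](O2)[C@H](OC2(C)C)C[C@@H](C)C=1)C(F)(F)F | intermediate
7 | (3R,5R,6S)‑1‑(1‑ethoxyethenyl)‑5,6‑(isopropylidenedioxy)‑3‑methylcyclohex‑1‑ene (ethoxydiene) | C=C(OCC)C=1[C@H](O2)[C@H](OC2(C)C)C[C@@H](C)C=1 | intermediate (not isolated)
8 | 1‑[(3R,5R,6S)‑5,6‑(isopropylidenedioxy)‑3‑methylcyclohex‑1‑en‑1‑yl]ethan‑1‑one | CC(=O)C=1[C@H](O2)[C@H](OC2(C)C)C[C@@H](C)C=1 | intermediate
9 | tert‑butyl({1‑[(3R,5R,6S)‑5,6‑(isopropylidenedioxy)‑3‑methylcyclohex‑1‑en‑1‑yl]ethenyl}oxy)dimethylsilane | C=C(O[Si](C)(C)C(C)(C)C)C=1[C@H](O2)[C@H](OC2(C)C)C[C@@H](C)C=1 | intermediate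
10 | (R)‑2‑methylbutan‑1‑ol | CC[C@@H](C)CO | starting material
11 | ethyl 2‑[bis(2,2,2‑trifluoroethoxy)phosphoryl]propanoate | CCOC(=O)C(C)P(=O)(OCC(F)(F)F)OCC(F)(F)F | starting material
12 | (R)‑2‑methylbutanal | CC[C@@H](C)C=O | intermediate (not isolated)
13 | ethyl (2Z,4R)‑2,4‑dimethylhex‑2‑enoate | CC[C@@H](C)/C=C(/C)C(=O)OCC | intermediate
14 | (2Z,4R)‑2,4‑dimethylhex‑2‑en‑1‑ol | CC[C@@H](C)/C=C(/C)CO | intermediate
15 | (2Z,4R)‑2,4‑dimethylhex‑2‑enal | CC[C@@H](C)/C=C(/C)C=O | intermediate
16 | Diels–Alder adduct: 4‑(TBSO)‑Δ4(4a)‑octalin‑1α‑carbaldehyde, 1β‑CH3, 2α‑[(R)‑butan‑2‑yl], 5β,6β‑isopropylidenedioxy, 8α‑CH3, 8aα‑H | CC[C@@H](C)[C@H]1CC(O[Si](C)(C)C(C)(C)C)=C2[C@H](O3)[C@H](OC3(C)C)C[C@@H](C)[C@@H]2[C@@]1(C)C=O | intermediate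
17 | (E)‑aldoxime of 16 | CC[C@@H](C)[C@H]1CC(O[Si](C)(C)C(C)(C)C)=C2[C@H](O3)[C@H](OC3(C)C)C[C@@H](C)[C@@H]2[C@@]1(C)/C=N/O | intermediate
18 | cis‑fused (4aα‑H, 8aα‑H) C4 ketone aldoxime | CC[C@@H](C)[C@H]1CC(=O)[C@@H]2[C@H](O3)[C@H](OC3(C)C)C[C@@H](C)[C@@H]2[C@@]1(C)/C=N/O | intermediate (not isolated)
19 | trans‑fused (4aβ‑H, 8aα‑H) C4 ketone aldoxime | CC[C@@H](C)[C@H]1CC(=O)[C@H]2[C@H](O3)[C@H](OC3(C)C)C[C@@H](C)[C@@H]2[C@@]1(C)/C=N/O | intermediate
20 | hydroximoyl chloride of 19 | CC[C@@H](C)[C@H]1CC(=O)[C@H]2[C@H](O3)[C@H](OC3(C)C)C[C@@H](C)[C@@H]2[C@@]1(C)/C(Cl)=N/O | intermediate (not isolated)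
21 | nitrile oxide from 20 | CC[C@@H](C)[C@H]1CC(=O)[C@H]2[C@H](O3)[C@H](OC3(C)C)C[C@@H](C)[C@@H]2[C@@]1(C)C#[N+][O-] | intermediate (not isolated)
22 | trans‑fused C4 ketone with C1α 4,5‑dihydroisoxazol‑3‑yl group | CC[C@@H](C)[C@H]1CC(=O)[C@H]2[C@H](O3)[C@H](OC3(C)C)C[C@@H](C)[C@@H]2[C@@]1(C)C4=NOCC4 | intermediate
23 | C3=C4 enol triflate of 22 | CC[C@@H](C)[C@H]1C=C(OS(=O)(=O)C(F)(F)F)[C@H]2[C@H](O3)[C@H](OC3(C)C)C[C@@H](C)[C@@H]2[C@@]1(C)C4=NOCC4 | intermediate
24 | Δ3‑octalin with C1α isoxazoline and 5β,6β‑acetonide | CC[C@@H](C)[C@H]1C=C[C@H]2[C@H](O3)[C@H](OC3(C)C)C[C@@H](C)[C@@H]2[C@@]1(C)C4=NOCC4 | intermediate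
25 | 5β,6β‑diol of 24 | CC[C@@H](C)[C@H]1C=C[C@H]2[C@H](O)[C@H](O)C[C@@H](C)[C@@H]2[C@@]1(C)C3=NOCC3 | intermediate
26 | β‑hydroxy imine from 25 | CC[C@@H](C)[C@H]1C=C[C@H]2[C@H](O)[C@H](O)C[C@@H](C)[C@@H]2[C@@]1(C)C(=N)CCO | intermediate (not isolated)
27 | triol: 5β,6β‑dihydroxy‑Δ3‑octalin with C1α 3‑hydroxypropanoyl (desacyl tandyukisin C) | CC[C@@H](C)[C@H]1C=C[C@H]2[C@H](O)[C@H](O)C[C@@H](C)[C@@H]2[C@@]1(C)C(=O)CCO | intermediate
28 | 3‑methylglutaconic acid ((E)‑3‑methylpent‑2‑enedioic acid) | OC(=O)C/C(C)=C/C(=O)O | starting material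
29 | 3‑methylglutaconic anhydride | CC1=CC(=O)OC(=O)C1 | intermediate
30 | 5,6‑O‑dibutylstannylene acetal of 27 | CC[C@@H](C)[C@H]1C=C[C@H]2[C@H](O3)[C@H](O[Sn]3(CCCC)CCCC)C[C@@H](C)[C@@H]2[C@@]1(C)C(=O)CCO | intermediate (not isolated)
31 | tandyukisin C | CC[C@@H](C)[C@H]1C=C[C@H]2[C@H](OC(=O)C/C(C)=C\C(=O)O)[C@H](O)C[C@@H](C)[C@@H]2[C@@]1(C)C(=O)CCO | target

**Summary**

Total step count: 20.
Longest linear sequence: 16 steps (steps 1–7, 11–18 and 20).

**Steps most likely to fail**

1. Step 11 (Diels–Alder). What may go wrong: Lewis‑acid‑induced Z to E isomerization of the enal before cycloaddition, a stepwise Mukaiyama–Michael pathway that erodes the stereospecificity, competing 1,2‑addition, or poor exo and facial control. The fallback sets out from 9 and 13 and comes back at 16. It drops the Lewis acid and the enal: diene 9 and the configurationally stable Z enoate 13 are combined under high pressure (about 13 kbar, CH2Cl2, 40 °C) in a purely thermal, concerted cycloaddition to give the ethyl ester adduct F1. Reduction with i‑Bu2AlH gives the neopentyl alcohol F2, and Dess–Martin oxidation returns aldehyde 16.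

2. Step 13 (ring‑fusion equilibration). What may go wrong: an unfavourable or slow cis/trans equilibrium at C4a under base. The fallback sets out from 18 and comes back at 22, and sets the ring fusion kinetically and stereospecifically instead. The cis‑fused keto oxime 18 is isolated and taken through the nitrile oxide/ethylene cycloaddition of step 14 to the cis‑fused isoxazoline ketone F3. Tf2O with 2,6‑di‑tert‑butyl‑4‑methylpyridine gives the more substituted C4=C4a enol triflate F4, which erases the C4a centre. Palladium‑catalysed formate reduction gives the C4=C4a alkene F5. m‑CPBA should epoxidize its less hindered α face, anti to the allylic C5 oxygen, giving the 4α,4aα‑epoxide F6. BF3·OEt2 at −78 °C then opens the tertiary C4a–O bond with a 1,2‑hydride shift from C4 (Meinwald rearrangement); the hydrogen arrives at C4a anti to the departing oxygen, on the β face, and gives the trans‑fused ketone 22 under non‑equilibrating conditions.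

3. Step 20 (final acylation). What may go wrong: loss of site selectivity through competing acylation of the primary hydroxyl. The fallback sets out from 27 and comes back at 31, replacing chemoselectivity by protection. TBDPSCl and imidazole silylate only the primary alcohol to give the silyl ether diol F7. The same stannylene‑mediated opening of anhydride 29 then gives the O‑5 half ester F8, and HF·pyridine in THF removes the silyl group to give 31.

Further compounds
F1 | step 11 | ethyl ester analogue of 16 (C1α CO2Et) | CC[C@@H](C)[C@H]1CC(O[Si](C)(C)C(C)(C)C)=C2[C@H](O3)[C@H](OC3(C)C)C[C@@H](C)[C@@H]2[C@@]1(C)C(=O)OCC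
F2 | step 11 | primary alcohol analogue of 16 (C1α CH2OH) | CC[C@@H](C)[C@H]1CC(O[Si](C)(C)C(C)(C)C)=C2[C@H](O3)[C@H](OC3(C)C)C[C@@H](C)[C@@H]2[C@@]1(C)CO
F3 | step 13 | cis‑fused (4aα‑H) isoxazoline ketone, C4a epimer of 22 | CC[C@@H](C)[C@H]1CC(=O)[C@@H]2[C@H](O3)[C@H](OC3(C)C)C[C@@H](C)[C@@H]2[C@@]1(C)C4=NOCC4
F4 | step 13 | C4=C4a enol triflate | CC[C@@H](C)[C@H]1CC(OS(=O)(=O)C(F)(F)F)=C2[C@H](O3)[C@H](OC3(C)C)C[C@@H](C)[C@@H]2[C@@]1(C)C4=NOCC4
F5 | step 13 | C4=C4a alkene (Δ4(4a)‑octalin) | CC[C@@H](C)[C@H]1CC=C2[C@H](O3)[C@H](OC3(C)C)C[C@@H](C)[C@@H]2[C@@]1(C)C4=NOCC4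
F6 | step 13 | 4α,4aα‑epoxide of F5 | CC[C@@H](C)[C@H]1C[C@H]5O[C@]52[C@H](O3)[C@H](OC3(C)C)C[C@@H](C)[C@@H]2[C@@]1(C)C4=NOCC4
F7 | step 20 | primary tert‑butyldiphenylsilyl ether of 27 | CC[C@@H](C)[C@H]1C=C[C@H]2[C@H](O)[C@H](O)C[C@@H](C)[C@@H]2[C@@]1(C)C(=O)CCO[Si](c3ccccc3)(c4ccccc4)C(C)(C)C
F8 | step 20 | primary tert‑butyldiphenylsilyl ether of 31 | CC[C@@H](C)[C@H]1C=C[C@H]2[C@H](OC(=O)C/C(C)=C\C(=O)O)[C@H](O)C[C@@H](C)[C@@H]2[C@@]1(C)C(=O)CCO[Si](c3ccccc3)(c4ccccc4)C(C)(C)C
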